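I started from a small charge: 10 µM of free catalyst has to turn over 20 mM of starting material, so I froze what the catalyst does late in a run and treated that stretch as pseudo-first-order in starting material.

| flask | starting material | second substrate | free catalyst | temperature | remark | time |
|---|---|---|---|---|---|---|
| Tuesday's | 20 mM | 20 mM | 10 µM | 75 °C | run made earlier |  |
| Friday's | 20 mM | 28 mM | 10 µM | 90 °C | run made earlier |  |
| Thursday's | 20 mM | 44 mM | 10 µM | 75 °C | run made earlier |  |
| Monday's | 20 mM | 20 mM | 15 µM | 90 °C | run made earlier |  |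
| midnight | 20 mM | 20.0 mM | 10 µM |  | everything together at the start at 60 °C, warmed to 90 °C at 80 s | 3.0 min |
| dawn | 20 mM | 20.0 mM | 10 µM | 90 °C | everything together at the start | 3.0 min |
| winter | 20 mM | 20.0 mM (fed, over 80 s) | 10 µM |  | the addition at 60 °C, then warmed to 90 °C; the feed brings no volume worth counting | 3.0 min |
| spring | 20 mM (fed, over 80 s) | 20.0 mM | 10 µM | 90 °C | all else is in the flask from the start; the feed brings no volume worth counting | 3.0 min |

| run | time / min | target / % | starting material / % |
|---|---|---|---|
| Tuesday's | 0.417 | 33.5 | 66.3 |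
| Tuesday's | 1.33 | 62.1 | 38.3 |
| Tuesday's | 2.00 | 71.8 | 27.7 |
| Tuesday's | 3.00 | 81.4 | 18.1 |
| Tuesday's | 5.00 | 91.8 | 8.2 |
| Tuesday's | 6.00 | 94.8 | 6.0 |
| Friday's | 0.667 | 57.3 | 42.8 |
| Friday's | 1.33 | 75.2 | 24.4 |
| Friday's | 2.00 | 85.3 | 14.3 |
| Friday's | 2.50 | 89.6 | 10.4 |
| Friday's | 3.00 | 92.1 | 7.1 |
| Friday's | 4.00 | 96.4 | 4.1 |
| Thursday's | 0.500 | 36.6 | 63.2 |
| Thursday's | 1.33 | 61.5 | 38.3 |
| Thursday's | 3.00 | 81.2 | 18.2 |
| Thursday's | 4.00 | 87.5 | 12.4 |
| Thursday's | 6.00 | 93.9 | 5.7 |
| Thursday's | 8.00 | 97.2 | 2.7 |
| Monday's | 0.333 | 50.7 | 48.7 |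
| Monday's | 0.833 | 74.9 | 25.1 |
| Monday's | 1.50 | 88.5 | 11.9 |
| Monday's | 2.50 | 96.5 | 3.9 |
| Monday's | 4.00 | 99.4 | 1.0 |

(scatter of a reading: 0.3 percentage points)

1. which flask leads in amount of target, in percent of the starting material charged ("all alike" within 1.5 percentage points) (midnight / dawn / winter / spring / all alike)
2. how much target is there at the end, in percent of the starting material charged: midnight
3. how much target is there at the end, in percent of the starting material charged: dawn
4. how much target is there at the end, in percent of the starting material charged: winter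
5. how much target is there at the end, in percent of the starting material charged: spring

- a reading or a percentage of target counts all its forms, free or not

Two rates carried my reckoning. Friday's run at 90 °C lost starting material late at 0.700 min⁻¹, and Tuesday's run at 75 °C at 0.396 min⁻¹. Since 60 °C, 75 °C and 90 °C are evenly spaced, I squared their ratio and took 3.13 as my estimate of the factor between the work of a minute at 90 °C and a minute at 60 °C. The 80 s cold stretch of midnight was therefore worth 0.426 min of hot time, which put midnight at 2.09 min on Friday's clock. Starting from Friday's 14.3 % at 2.00 min, the late rate left 13.4 %, so I expected 86.6 % of target in midnight. Tuesday's and Thursday's runs read 38.3 % and 38.3 % at 1.33 min despite different second substrate, so I gave winter the same figure and took Friday's 92.1 % for dawn. Spring, with its starting material fed in, lay outside this clock.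

The forecast named dawn, with 86.4 % for midnight, 92.3 % for dawn, 86 % for winter and 87.7 % for spring, suspecting “target binding catalyst”.

The flasks gave 86.4 % in midnight, 92.8 % in dawn, 86.5 % in winter and 87.5 % in spring, so dawn led.

    catalyst intermediate A → free catalyst + target (k = 200 s⁻¹, Ea = 69.0 kJ mol⁻¹)
    second substrate + free catalyst ⇌ catalyst intermediate B (K = 87.0 M⁻¹, k = 11000 M⁻¹ s⁻¹, Ea = 33.0 kJ mol⁻¹, ΔH = −59.0 kJ mol⁻¹)
    starting material + free catalyst ⇌ catalyst intermediate A (K = 130 M⁻¹, k = 5300 M⁻¹ s⁻¹, Ea = 13.0 kJ mol⁻¹, ΔH = −32.0 kJ mol⁻¹)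
    catalyst intermediate B → free catalyst + second product (k = 2600 s⁻¹, Ea = 52.0 kJ mol⁻¹)
    free catalyst → spent catalyst (k = 5.10 × 10⁻⁵ s⁻¹, Ea = 121 kJ mol⁻¹)
    free catalyst + target ⇌ idle complex (K = 150 M⁻¹, k = 19.0 M⁻¹ s⁻¹, Ea = 40.0 kJ mol⁻¹, ΔH = −32.0 kJ mol⁻¹)
    (constants at 90 °C)

Midnight's clock stood 0.907 min behind dawn's, and the late rate over that gap turned dawn's 7.23 % of starting material into 13.6 %, against the 13.6 % midnight held. The step of free catalyst and target forming idle complex is the largest single effect on that gap, though not the main reason for it: without that step, the gap between dawn and midnight shrinks from 6.3 percentage points to 0.59 points, with midnight itself at 99.3 %.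

For midnight left until 12 min, the same worth gave 11.1 min on the clock, and from Friday's 4.1 % at 4.00 min that left 0.0285 % of starting material; the flask held 0.033 %.

(The numbers in the tables stem from a simulated flask from invented constants, noise included.)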